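**Retrosynthetic overview** (spiro[5.5]undecane numbering throughout: ring B = C1–C6, C6 spiro, ring A = C6–C11)
1. The strategy rests on the C3(OH)(CH3)–C4(Br) unit of ring B. C4 is treated as a masked ketone, so C3/C4 is an α-ketol and the C3–C4 bond can be made by acyl-anion addition.
2. Endgame, read backwards: C11=CH2 from the C11 ketone; trans C4–Br/C3–OH from bromide opening of the C3,C4 cyclic sulfate; the cyclic sulfate from the cis diol; the cis diol from α-ketol 13.
3. Key disconnection C3–C4: carbene-catalysed benzoin addition of the C4 aldehyde to the C3 methyl ketone in keto aldehyde 12 closes ring B (second ring).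
4. C6 quaternary centre of 12: the C6–C1 bond is made last, by Mukaiyama–Michael addition of a regiodefined C6 enol silane to butenone, because the last group added to C6 enters trans to the C8 bromine. The C5–C4 arm comes from vinyl addition to the C6 exocyclic enone, then ozonolysis.
5. Ring A (first ring): bromonium-induced 6-endo cyclisation of γ-prenylated allyl acetoacetate, which sets C8.

Key step: step 7

Assumption: the sense of induction of the two chiral organocatalysts (steps 2 and 7) cannot be read off for this substrate, so for each the antipode that gives the drawn configuration is taken after one run with either enantiomer.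

Step 1
Reactants: 1 allyl acetoacetate (prop-2-en-1-yl 3-oxobutanoate); 2 1-bromo-3-methylbut-2-ene
Product: 3 prop-2-en-1-yl 7-methyl-3-oxooct-6-enoate
Conditions: NaH, THF, 0 °C; n-BuLi, 0 °C; then 2, 0 °C → rt; aq. HCl
Reagents that add atoms: none
Why: γ-Alkylation of the acetoacetate dianion: the terminal carbanion is the more nucleophilic site and displaces the allylic bromide (SN2), while the ester stays protected as its enolate.

Step 2
Reactants: 3 prop-2-en-1-yl 7-methyl-3-oxooct-6-enoate
Product: 4 prop-2-en-1-yl (3S)-3-bromo-2,2-dimethyl-6-oxocyclohexane-1-carboxylate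
Conditions: chiral BINOL-derived N-triflyl thiophosphoramide Lewis base (10 mol%), 1,3-dibromo-5,5-dimethylhydantoin (0.55 equiv), toluene/CH2Cl2, −78 °C
Reagents that add atoms: 1,3-dibromo-5,5-dimethylhydantoin, CC1(C)N(Br)C(=O)N(Br)C1=O
Why: Proposed new method: a chiral Lewis base–Br+ complex should transfer bromine to one face of the electron-rich trisubstituted alkene while the carbon of the hydrogen-bonded Z-enol (C6) opens the bromonium ion at the tertiary carbon C7 through a chair transition state (6-endo, Markovnikov), so that ring A closes and C8 becomes S; the closest known reactions are the Lewis-base-catalysed enantioselective bromonium polyene cyclisation with arene terminators and the racemic bromonium cyclisation of olefinic β-dicarbonyl compounds, and the new element is the enol carbon as terminator under chiral control.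

Step 3
Reactants: 4 prop-2-en-1-yl (3S)-3-bromo-2,2-dimethyl-6-oxocyclohexane-1-carboxylate
Product: 6 (4S)-4-bromo-3,3-dimethyl-2-methylidenecyclohexan-1-one, via β-keto acid 5 (not isolated)
Conditions: Pd(PPh3)4 (3 mol%), morpholine, THF, 0 °C; then 37% aq. CH2O, AcOH, 0 °C → rt
Reagents that add atoms: formaldehyde, C=O
Why: Tsuji–Trost deallylation (zerovalent palladium, morpholine as allyl acceptor) frees the β-keto acid as its morpholinium salt, and a Mannich reaction at the doubly activated C6 followed by decarboxylative loss of morpholine places the methylene group at C6 only; C8 is untouched.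

Step 4
Reactants: 6 (4S)-4-bromo-3,3-dimethyl-2-methylidenecyclohexan-1-one
Product: 7 {[(4S)-4-bromo-3,3-dimethyl-2-(prop-2-en-1-yl)cyclohex-1-en-1-yl]oxy}trimethylsilane
Conditions: CH2=CHMgBr, CuBr·SMe2 (10 mol%), TMSCl, THF, −78 °C; then Et3N, pentane, filtration
Reagents that add atoms: vinylmagnesium bromide, C=C[Mg]Br; chlorotrimethylsilane, C[Si](C)(C)Cl
Why: Copper-catalysed conjugate addition of the vinyl Grignard reagent to the unhindered exocyclic methylene carbon (C5) with in situ silylation traps the enolate as the enol silane with its double bond fixed between C6 and C11, a regiodefined enolate equivalent that deprotonation of the ketone would not give.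

Step 5
Reactants: 7 {[(4S)-4-bromo-3,3-dimethyl-2-(prop-2-en-1-yl)cyclohex-1-en-1-yl]oxy}trimethylsilane; 8 but-3-en-2-one
Product: 10 (2S,4S)-4-bromo-3,3-dimethyl-2-(3-oxobutyl)-2-(prop-2-en-1-yl)cyclohexan-1-one, via side-chain enol silane 9 (not isolated)
Conditions: Tf2NH (3 mol%), CH2Cl2, −78 °C; then 1 M HCl, THF, 0 °C
Reagents that add atoms: none
Why: Mukaiyama–Michael addition catalysed by TMSNTf2 formed from Tf2NH: C6 of the enol silane attacks the terminal carbon of butenone along the axial direction, anti to the pseudoaxial C7 methyl of the half-chair that keeps the C8 bromine pseudoequatorial, so the 3-oxobutyl arm should enter trans to bromine and C6 becomes S; the silyl group moves to the side-chain enol and is removed on acidic work-up.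

Step 6
Reactants: 10 (2S,4S)-4-bromo-3,3-dimethyl-2-(3-oxobutyl)-2-(prop-2-en-1-yl)cyclohexan-1-one
Product: 12 2-[(1S,3S)-3-bromo-2,2-dimethyl-6-oxo-1-(3-oxobutyl)cyclohexyl]acetaldehyde, via ozonide 11 (not isolated)
Conditions: O3, CH2Cl2, −78 °C; then Me2S, −78 °C → rt
Reagents that add atoms: ozone, [O-][O+]=O
Why: Ozonolysis with reductive work-up cleaves the only C=C bond and turns the allyl arm into the C5–C4 acetaldehyde arm; ketones, bromide and both stereocentres are inert, and the keto aldehyde is used at once.

Step 7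
Reactants: 12 2-[(1S,3S)-3-bromo-2,2-dimethyl-6-oxo-1-(3-oxobutyl)cyclohexyl]acetaldehyde
Product: 13 (3R,6S,8S)-8-bromo-3-hydroxy-3,7,7-trimethylspiro[5.5]undecane-4,11-dione
Conditions: chiral aminoindanol-derived N-C6F5 triazolium tetrafluoroborate (15 mol%), Et3N (15 mol%), toluene, 4 Å MS, rt
Reagents that add atoms: none
Why: The carbene released from the triazolium salt adds to the aldehyde carbon C4 and proton transfer gives the enaminol (acyl-anion equivalent), whose C4 attacks the methyl ketone carbon C3; proton transfer and expulsion of the carbene then release the α-ketol and the catalyst. The closest known reaction type is the carbene-catalysed intramolecular crossed aldehyde–ketone benzoin reaction of 6-oxoheptanal-type substrates, including its enantioselective form with chiral triazolium salts. Ring B closes in the 6-exo-trig mode by formation of the C3–C4 bond. The new C3 stereocentre (R, hydroxyl cis to C11) is controlled by the chiral carbene together with a chair transition state in which the bulky C7 is equatorial and C11 axial on the forming ring and the ketone oxygen is held next to the enaminol hydroxyl by a hydrogen bond, which places the C3 oxygen equatorial and therefore cis to C11. The step needs chemoselectivity for acyl-anion addition over aldol condensation and for the C3 ketone over the C11 ketone: there is a single aldehyde, attack on the neopentylic C11 ketone would give a four-membered ring, and the weak amine base at room temperature keeps enolisation slow and leaves the neopentylic C8 bromide alone.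

Step 8
Reactants: 13 (3R,6S,8S)-8-bromo-3-hydroxy-3,7,7-trimethylspiro[5.5]undecane-4,11-dione
Product: 14 (3R,4S,6S,8S)-8-bromo-3,4-dihydroxy-3,7,7-trimethylspiro[5.5]undecan-11-one
Conditions: LiBH(s-Bu)3 (2.2 equiv), THF, −78 °C; then H2O
Reagents that add atoms: none
Why: Reduction with a bulky hydride: the axial face of the C4 ketone is shielded by the axial C11 on C6, so hydride should enter equatorially and give the axial C4 alcohol cis to the C3 hydroxyl (4S), while the neopentylic C11 ketone is too hindered to react at −78 °C.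

Step 9
Reactants: 14 (3R,4S,6S,8S)-8-bromo-3,4-dihydroxy-3,7,7-trimethylspiro[5.5]undecan-11-one
Product: 16 (3R,4S,6S,8S)-8-bromo-3,7,7-trimethyl-11-oxospiro[5.5]undecane-3,4-diyl sulfate, via cyclic sulfite 15 (not isolated)
Conditions: SOCl2, Et3N, CH2Cl2, 0 °C; then RuCl3 (1 mol%), NaIO4, MeCN/H2O, 0 °C
Reagents that add atoms: thionyl chloride, O=S(Cl)Cl; sodium periodate, [Na+].[O-]I(=O)(=O)=O
Why: Cyclic sulfate formation from a cis 1,2-diol: thionyl chloride closes the five-membered sulfite and RuO4 generated catalytically oxidises sulfur; no C–O bond is broken, so C3 and C4 keep their configuration.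

Step 10
Reactants: 16 (3R,4S,6S,8S)-8-bromo-3,7,7-trimethyl-11-oxospiro[5.5]undecane-3,4-diyl sulfate
Product: 18 (3R,4R,6S,8S)-4,8-dibromo-3-hydroxy-3,7,7-trimethylspiro[5.5]undecan-11-one, via lithium bromoalkyl sulfate 17 (not isolated)
Conditions: LiBr, THF, 40 °C; then 20% aq. H2SO4, Et2O, rt
Reagents that add atoms: lithium bromide, [Li+].[Br-]; water, O
Why: SN2 opening of the cyclic sulfate by bromide at the secondary carbon C4 with inversion (the tertiary C3 is not attacked) should give the trans 4-bromo 3-sulfate with C4 now R, and acid hydrolysis of the tertiary sulfate monoester, by S–O cleavage or by bromine-assisted C–O cleavage with water returning anti to bromine, keeps the configuration at C3.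

Step 11
Reactants: 18 (3R,4R,6S,8S)-4,8-dibromo-3-hydroxy-3,7,7-trimethylspiro[5.5]undecan-11-one
Product: 19 (3R,4R,6R,8S)-4,8-dibromo-3,7,7-trimethyl-11-methylidenespiro[5.5]undecan-3-ol
Conditions: Cp2TiMe2 (3 equiv), toluene, 70 °C, dark
Reagents that add atoms: dimethyltitanocene, C[Ti](C)(C1C=CC=C1)C1C=CC=C1
Why: Petasis methylenation: the titanium methylidene formed thermally from Cp2TiMe2 should convert the hindered C11 ketone into the exocyclic alkene under non-basic conditions, so the trans bromohydrin is not closed to an epoxide and the C8 bromide is not eliminated; the tertiary hydroxyl only consumes reagent.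

**Compound list**
1 | allyl acetoacetate (prop-2-en-1-yl 3-oxobutanoate) | C=CCOC(=O)CC(C)=O | starting material
2 | 1-bromo-3-methylbut-2-ene | CC(C)=CCBr | starting material
3 | prop-2-en-1-yl 7-methyl-3-oxooct-6-enoate | C=CCOC(=O)CC(=O)CCC=C(C)C | intermediate
4 | prop-2-en-1-yl (3S)-3-bromo-2,2-dimethyl-6-oxocyclohexane-1-carboxylate (C1 epimers and enol form) | O=C1CC[C@H](Br)C(C)(C)C1C(=O)OCC=C | intermediate
5 | (3S)-3-bromo-2,2-dimethyl-6-oxocyclohexane-1-carboxylic acid (present as morpholinium salt) | O=C1CC[C@H](Br)C(C)(C)C1C(=O)O | intermediate (not isolated)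
6 | (4S)-4-bromo-3,3-dimethyl-2-methylidenecyclohexan-1-one | C=C1C(=O)CC[C@H](Br)C1(C)C | intermediate
7 | {[(4S)-4-bromo-3,3-dimethyl-2-(prop-2-en-1-yl)cyclohex-1-en-1-yl]oxy}trimethylsilane | C=CCC1=C(O[Si](C)(C)C)CC[C@H](Br)C1(C)C | intermediate
8 | but-3-en-2-one | C=CC(C)=O | starting material
9 | trimethylsilyl enol ether of 10 at the side-chain ketone (E/Z mixture, ring stereocentres as in 10) | O=C1CC[C@H](Br)C(C)(C)[C@@]1(CC=C)CC=C(C)O[Si](C)(C)C | intermediate (not isolated)
10 | (2S,4S)-4-bromo-3,3-dimethyl-2-(3-oxobutyl)-2-(prop-2-en-1-yl)cyclohexan-1-one (allyl cis, 3-oxobutyl trans to Br) | O=C1CC[C@H](Br)C(C)(C)[C@@]1(CC=C)CCC(C)=O | intermediate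
11 | 1,2,4-trioxolane (ozonide) of the allyl group of 10 (epimers at the trioxolane carbon, ring stereocentres as in 10) | O=C1CC[C@H](Br)C(C)(C)[C@@]1(CC2OCOO2)CCC(C)=O | intermediate (not isolated)
12 | 2-[(1S,3S)-3-bromo-2,2-dimethyl-6-oxo-1-(3-oxobutyl)cyclohexyl]acetaldehyde | O=C1CC[C@H](Br)C(C)(C)[C@@]1(CC=O)CCC(C)=O | intermediate
13 | (3R,6S,8S)-8-bromo-3-hydroxy-3,7,7-trimethylspiro[5.5]undecane-4,11-dione | O=C1CC[C@H](Br)C(C)(C)[C@@]12CC[C@@](C)(O)C(=O)C2 | intermediate
14 | (3R,4S,6S,8S)-8-bromo-3,4-dihydroxy-3,7,7-trimethylspiro[5.5]undecan-11-one (cis diol) | O=C1CC[C@H](Br)C(C)(C)[C@@]12CC[C@@](C)(O)[C@@H](O)C2 | intermediate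
15 | cyclic sulfite of 14 (both epimers at sulfur) | O=C1CC[C@H](Br)C(C)(C)[C@@]12CC[C@@]3(C)OS(=O)O[C@H]3C2 | intermediate (not isolated)
16 | (3R,4S,6S,8S)-8-bromo-3,7,7-trimethyl-11-oxospiro[5.5]undecane-3,4-diyl sulfate (cyclic sulfate of 14) | O=C1CC[C@H](Br)C(C)(C)[C@@]12CC[C@@]3(C)OS(=O)(=O)O[C@H]3C2 | intermediate
17 | lithium (3R,4R,6S,8S)-4,8-dibromo-3,7,7-trimethyl-11-oxospiro[5.5]undecan-3-yl sulfate | O=C1CC[C@H](Br)C(C)(C)[C@@]12CC[C@@](C)(OS(=O)(=O)[O-])[C@H](Br)C2.[Li+] | intermediate (not isolated)
18 | (3R,4R,6S,8S)-4,8-dibromo-3-hydroxy-3,7,7-trimethylspiro[5.5]undecan-11-one | O=C1CC[C@H](Br)C(C)(C)[C@@]12CC[C@@](C)(O)[C@H](Br)C2 | intermediate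
19 | (3R,4R,6R,8S)-4,8-dibromo-3,7,7-trimethyl-11-methylidenespiro[5.5]undecan-3-ol (CNP0114057.1) | C=C1CC[C@H](Br)C(C)(C)[C@@]12CC[C@@](C)(O)[C@H](Br)C2 | target

**Step count**
Total: 11 steps. Longest linear sequence: 11 steps (1 to 19).

**Three steps most likely to fail**

Step 2 (bears the label "Proposed new method"). The chiral bromine carrier may fail to discriminate the two alkene faces, bromine may be transferred to the enol carbon, or the bromonium ion may be captured through the enol oxygen instead of carbon. The fallback uses known chemistry, sets out from 3 and comes back at 6. A racemic bromonium cyclisation with 2,4,4,6-tetrabromocyclohexa-2,5-dienone in MeNO2 at 0 °C should give racemic prop-2-en-1-yl 3-bromo-2,2-dimethyl-6-oxocyclohexane-1-carboxylate F1. The conditions of step 3 should turn it, through racemic 3-bromo-2,2-dimethyl-6-oxocyclohexane-1-carboxylic acid F2, into racemic 4-bromo-3,3-dimethyl-2-methylidenecyclohexan-1-one F3. F3 is resolved by preparative chromatography on a chiral stationary phase; the (4S)-enantiomer is 6, and (4R)-4-bromo-3,3-dimethyl-2-methylidenecyclohexan-1-one F4 is set aside.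

Step 7. The acyl-anion equivalent may attack the wrong face of the C3 ketone, or base-induced intramolecular aldol condensation of the keto aldehyde may outrun carbene addition.

Step 5. Bond formation at the congested C6 may fail (protodesilylation to the ketone, polymerisation of butenone), or the electrophile may enter on the wrong face. The fallback sets out from 4 and 8 and comes back at 12, leaving out steps 3 to 6. It builds the quaternary centre while C6 still carries the ester and then turns the ester into the C5–C4 arm with retention: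
- Michael addition of 4 to 8 (K2CO3, acetone, rt) should give prop-2-en-1-yl (1S,3S)-3-bromo-2,2-dimethyl-6-oxo-1-(3-oxobutyl)cyclohexane-1-carboxylate F5, with the 3-oxobutyl arm trans to bromine for the same reason as in step 5.
- Deallylation (Pd(PPh3)4, morpholine, THF, 0 °C) gives (1S,3S)-3-bromo-2,2-dimethyl-6-oxo-1-(3-oxobutyl)cyclohexane-1-carboxylic acid F6, kept cold.
- Oxalyl chloride (cat. DMF, CH2Cl2, 0 °C) gives (1S,3S)-3-bromo-2,2-dimethyl-6-oxo-1-(3-oxobutyl)cyclohexane-1-carbonyl chloride F7.
- Diazomethane (Et2O, 0 °C) gives (2S,4S)-4-bromo-2-(2-diazoacetyl)-3,3-dimethyl-2-(3-oxobutyl)cyclohexan-1-one F8.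
- Photochemical Wolff rearrangement in the presence of EtSH (Arndt–Eistert homologation, migration with retention) gives S-ethyl 2-[(1S,3S)-3-bromo-2,2-dimethyl-6-oxo-1-(3-oxobutyl)cyclohexyl]ethanethioate F9.
- Fukuyama reduction (Et3SiH, Pd/C, acetone, rt) gives 12.

Further compounds
F1 | step 2 | racemic prop-2-en-1-yl 3-bromo-2,2-dimethyl-6-oxocyclohexane-1-carboxylate | O=C1CCC(Br)C(C)(C)C1C(=O)OCC=C
F2 | step 2 | racemic 3-bromo-2,2-dimethyl-6-oxocyclohexane-1-carboxylic acid | O=C1CCC(Br)C(C)(C)C1C(=O)O
F3 | step 2 | racemic 4-bromo-3,3-dimethyl-2-methylidenecyclohexan-1-one | C=C1C(=O)CCC(Br)C1(C)C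
F4 | step 2 | (4R)-4-bromo-3,3-dimethyl-2-methylidenecyclohexan-1-one | C=C1C(=O)CC[C@@H](Br)C1(C)C
F5 | step 5 | prop-2-en-1-yl (1S,3S)-3-bromo-2,2-dimethyl-6-oxo-1-(3-oxobutyl)cyclohexane-1-carboxylate | O=C1CC[C@H](Br)C(C)(C)[C@@]1(C(=O)OCC=C)CCC(C)=O
F6 | step 5 | (1S,3S)-3-bromo-2,2-dimethyl-6-oxo-1-(3-oxobutyl)cyclohexane-1-carboxylic acid | O=C1CC[C@H](Br)C(C)(C)[C@@]1(C(=O)O)CCC(C)=O
F7 | step 5 | (1S,3S)-3-bromo-2,2-dimethyl-6-oxo-1-(3-oxobutyl)cyclohexane-1-carbonyl chloride | O=C1CC[C@H](Br)C(C)(C)[C@@]1(C(Cl)=O)CCC(C)=O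
F8 | step 5 | (2S,4S)-4-bromo-2-(2-diazoacetyl)-3,3-dimethyl-2-(3-oxobutyl)cyclohexan-1-one | O=C1CC[C@H](Br)C(C)(C)[C@@]1(C(=O)C=[N+]=[N-])CCC(C)=O
F9 | step 5 | S-ethyl 2-[(1S,3S)-3-bromo-2,2-dimethyl-6-oxo-1-(3-oxobutyl)cyclohexyl]ethanethioate | O=C1CC[C@H](Br)C(C)(C)[C@@]1(CC(=O)SCC)CCC(C)=O
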